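**Retrosynthetic overview**
1. The C4 carbonyl and the free 3'-OH lead back to a MOM-protected (2S)-flavan. C4 is oxidised late because it is the benzylic position para to the 7-OMe and ortho to O1.
2. Ring C of the flavan is cut at both of its bonds to ring A, C4–C4a and O1–C8a. This gives 1-iodo-2,3-dimethoxybenzene and an (S)-2-aryloxetane that already holds O1, C2, C3 and C4; a Catellani-type annulation (Pd(OAc)2 with a norbornene mediator) joins them.
3. Feature used: in ring A the neighbouring carbons C4a and C8a carry C4 and O1, and the next carbon, C8, is already methoxylated. An iodide at C8a therefore has a single ortho C–H (C4a), and it has the ortho substituent that forces norbornene out after the alkylation.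
4. The oxetane leads back through the (S)-1,3-diol and the (S)-β-hydroxy ester to the β-keto ester made from 3-hydroxy-4,5-dimethoxybenzaldehyde. C2 is set by hydrogenation with RuCl2[(R)-BINAP], and its C–O bond is not broken afterwards.
5. Ring order: rings A and B are bought, the oxetane is built as a strained carrier, and ring C is the only ring of the target that is closed.

Key step: step 7

Assumption: alcohol 10 is carried on as the mixture of its C4 epimers, because C4 becomes trigonal in step 9; its SMILES therefore has no descriptor at C4.

**Step 1**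
Reactants: 1 3-hydroxy-4,5-dimethoxybenzaldehyde
Product: 2 3,4-dimethoxy-5-(methoxymethoxy)benzaldehyde
Conditions: MOMCl, i-Pr2NEt, CH2Cl2, 0 °C to rt
Reagents that add atoms: chloromethyl methyl ether (MOMCl), COCCl
Why: O-alkylation of the phenol (MOM acetal protection) masks the only acidic O–H before the basic, hydridic and palladium steps and leaves the aldehyde untouched.

**Step 2**
Reactants: 2 3,4-dimethoxy-5-(methoxymethoxy)benzaldehyde
Product: 3 ethyl 3-[3,4-dimethoxy-5-(methoxymethoxy)phenyl]-3-oxopropanoate
Conditions: ethyl diazoacetate, SnCl2 (15 mol %), CH2Cl2, rt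
Reagents that add atoms: ethyl diazoacetate, CCOC(=O)C=[N+]=[N-]
Why: Roskamp homologation, in which the mild Lewis acid activates the aldehyde, the diazo carbon adds, and a 1,2-hydride shift with loss of N2 gives the β-keto ester in one operation.

**Step 3**
Reactants: 3 ethyl 3-[3,4-dimethoxy-5-(methoxymethoxy)phenyl]-3-oxopropanoate
Product: 4 ethyl (3S)-3-[3,4-dimethoxy-5-(methoxymethoxy)phenyl]-3-hydroxypropanoate
Conditions: RuCl2[(R)-BINAP] (1 mol %), H2 (20 bar), EtOH, 50 °C
Reagents that add atoms: none
Why: Noyori asymmetric hydrogenation, in which the chelated keto ester takes hydride on the Re face of the ketone under control of the (R)-BINAP ligand, the same spatial sense that gives (R)-alcohols from alkyl β-keto esters and reads (S) here because the aryl group outranks CH2CO2Et.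

**Step 4**
Reactants: 4 ethyl (3S)-3-[3,4-dimethoxy-5-(methoxymethoxy)phenyl]-3-hydroxypropanoate
Product: 5 (1S)-1-[3,4-dimethoxy-5-(methoxymethoxy)phenyl]propane-1,3-diol
Conditions: LiAlH4, THF, 0 °C to rt
Reagents that add atoms: none
Why: Hydride reduction of the ester to the primary alcohol does not involve the carbinol centre, and the aryl ethers and the MOM acetal are inert to it.

**Step 5**
Reactants: 5 (1S)-1-[3,4-dimethoxy-5-(methoxymethoxy)phenyl]propane-1,3-diol
Product: 6 (3S)-3-[3,4-dimethoxy-5-(methoxymethoxy)phenyl]-3-hydroxypropyl 4-methylbenzenesulfonate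
Conditions: TsCl (1.05 equiv), Et3N, DMAP (5 mol %), CH2Cl2, 0 °C
Reagents that add atoms: 4-toluenesulfonyl chloride (TsCl), Cc1ccc(cc1)S(=O)(=O)Cl
Why: Selective sulfonylation, since the unhindered primary hydroxyl reacts faster than the secondary benzylic one, so the leaving group sits on the carbon that will become C4 and the stereocentre keeps its oxygen.

**Step 6**
Reactants: 6 (3S)-3-[3,4-dimethoxy-5-(methoxymethoxy)phenyl]-3-hydroxypropyl 4-methylbenzenesulfonate
Product: 7 (2S)-2-[3,4-dimethoxy-5-(methoxymethoxy)phenyl]oxetane
Conditions: KOt-Bu (1.2 equiv), THF, 0 °C to rt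
Reagents that add atoms: none
Why: Intramolecular Williamson etherification (4-exo-tet), in which the secondary alkoxide displaces the primary tosylate, so the C–O bond at the stereocentre is not touched and the (S) configuration is kept.

**Step 7**
Reactants: 7 (2S)-2-[3,4-dimethoxy-5-(methoxymethoxy)phenyl]oxetane; 8 1-iodo-2,3-dimethoxybenzene
Product: 9 (2S)-2-[3,4-dimethoxy-5-(methoxymethoxy)phenyl]-7,8-dimethoxychromane
Conditions: Pd(OAc)2 (10 mol %), 2-dicyclohexylphosphino-2',6'-diisopropoxybiphenyl (RuPhos, 20 mol %), potassium 5-norbornene-2-carboxylate (50 mol %), K2CO3 (2 equiv), NMP, 110 °C, 8 (1.5 equiv) added slowly by syringe pump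
Reagents that add atoms: none
Why: Proposed new method: zerovalent palladium inserts into the C–I bond of 8, norbornene carbopalladation and base-assisted C–H palladation at the only free ortho position (the future C4a) give the five-membered aryl–norbornyl palladacycle, whose electron-rich divalent palladium attacks the O–CH2 carbon of 7 in an SN2-type oxidative addition to a tetravalent alkylpalladium alkoxide; C(sp2)–C(sp3) reductive elimination then makes C4–C4a, the arene, now flanked by the new chain and the C8 methoxy group, expels norbornene by β-carbon elimination, and the tethered alkoxide displaces iodide on the arylpalladium. The closest known reaction type is the Catellani-type annulation of aryl iodides with terminal epoxides to 2,3-dihydrobenzofurans, extended here by one carbon to the less electrophilic but almost equally strained oxetane, which is why the norbornene carries a potassium carboxylate that can hold K+ against the oxetane oxygen close to the metal and why the temperature is raised. Ring C closes by C–O reductive elimination from a seven-membered oxapalladacycle (Pd, C8a, C4a, C4, C3, C2, O1), the same event as an intramolecular Buchwald–Hartwig etherification, which is known to turn 1-substituted 3-(2-haloaryl)propan-1-ols into chromans with retention. No stereocentre is created, because the C2–O1 bond of 7 is never broken and (S) is carried over unchanged. The step needs opening at CH2 and not at the benzylic C2, which is secured by the bulk of the palladacycle and by the absence of any Brønsted or strong Lewis acid that could ionise C2–O, and it needs a single site on the arene, which is secured by the C8 methoxy group blocking the second ortho position. The bulky electron-rich biarylphosphine replaces a simple triarylphosphine to favour C–O reductive elimination over β-hydride loss from C2, K2CO3 takes up the HI of the balanced equation, and slow addition of 8 keeps the palladacycle from being arylated by a second molecule of iodide.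

**Step 8**
Reactants: 9 (2S)-2-[3,4-dimethoxy-5-(methoxymethoxy)phenyl]-7,8-dimethoxychromane
Product: 10 (2S)-2-[3,4-dimethoxy-5-(methoxymethoxy)phenyl]-7,8-dimethoxychroman-4-ol (mixture of C4 epimers)
Conditions: DDQ (1.2 equiv), CH2Cl2/pH 7 phosphate buffer (10:1), 0 °C to rt
Reagents that add atoms: water, O
Why: DDQ benzylic oxidation by hydride abstraction, known to functionalise flavans at C4, should pick C4 because its cation is stabilised by the para 7-methoxy group and the ortho ring oxygen O1, whereas C2–H depends on ring B, whose para 4'-methoxy group is twisted out of conjugation by two ortho neighbours, and water then captures the cation while the buffer holds back acid-induced loss of H-3.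

**Step 9**
Reactants: 10 (2S)-2-[3,4-dimethoxy-5-(methoxymethoxy)phenyl]-7,8-dimethoxychroman-4-ol
Product: 11 (2S)-2-[3,4-dimethoxy-5-(methoxymethoxy)phenyl]-7,8-dimethoxychroman-4-one
Conditions: activated MnO2 (15 equiv), CH2Cl2, rt
Reagents that add atoms: none
Why: MnO2 oxidation of a benzylic alcohol is neutral and heterogeneous, so both C4 epimers (and any ketone already formed in step 8) converge on 11 without the base that could open ring C and scramble C2.

**Step 10**
Reactants: 11 (2S)-2-[3,4-dimethoxy-5-(methoxymethoxy)phenyl]-7,8-dimethoxychroman-4-one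
Product: 12 (2S)-2-(3-hydroxy-4,5-dimethoxyphenyl)-7,8-dimethoxychroman-4-one (target CNP0402697.1)
Conditions: 3 M aq. HCl, THF, 40 °C
Reagents that add atoms: none
Why: Acid-catalysed acetal hydrolysis frees the 3'-phenol while the methyl ethers stay, and acid is chosen because flavanones lose C2 integrity through base-induced retro-oxa-Michael opening to the chalcone.

**Compound list**
1 | 3-hydroxy-4,5-dimethoxybenzaldehyde | COc1cc(C=O)cc(O)c1OC | starting material
2 | 3,4-dimethoxy-5-(methoxymethoxy)benzaldehyde | COc1cc(C=O)cc(OCOC)c1OC | intermediate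
3 | ethyl 3-[3,4-dimethoxy-5-(methoxymethoxy)phenyl]-3-oxopropanoate | CCOC(=O)CC(=O)c1cc(OC)c(OC)c(OCOC)c1 | intermediate
4 | ethyl (3S)-3-[3,4-dimethoxy-5-(methoxymethoxy)phenyl]-3-hydroxypropanoate | CCOC(=O)C[C@H](O)c1cc(OC)c(OC)c(OCOC)c1 | intermediate
5 | (1S)-1-[3,4-dimethoxy-5-(methoxymethoxy)phenyl]propane-1,3-diol | OCC[C@H](O)c1cc(OC)c(OC)c(OCOC)c1 | intermediate
6 | (3S)-3-[3,4-dimethoxy-5-(methoxymethoxy)phenyl]-3-hydroxypropyl 4-methylbenzenesulfonate | Cc1ccc(cc1)S(=O)(=O)OCC[C@H](O)c1cc(OC)c(OC)c(OCOC)c1 | intermediate
7 | (2S)-2-[3,4-dimethoxy-5-(methoxymethoxy)phenyl]oxetane | COc1cc([C@@H]2CCO2)cc(OCOC)c1OC | intermediate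
8 | 1-iodo-2,3-dimethoxybenzene | COc1cccc(I)c1OC | starting material
9 | (2S)-2-[3,4-dimethoxy-5-(methoxymethoxy)phenyl]-7,8-dimethoxychromane | COc1cc([C@@H]2CCc3ccc(OC)c(OC)c3O2)cc(OCOC)c1OC | intermediate
10 | (2S)-2-[3,4-dimethoxy-5-(methoxymethoxy)phenyl]-7,8-dimethoxychroman-4-ol, C4 epimers | COc1cc([C@@H]2CC(O)c3ccc(OC)c(OC)c3O2)cc(OCOC)c1OC | intermediate
11 | (2S)-2-[3,4-dimethoxy-5-(methoxymethoxy)phenyl]-7,8-dimethoxychroman-4-one | COc1cc([C@@H]2CC(=O)c3ccc(OC)c(OC)c3O2)cc(OCOC)c1OC | intermediate
12 | (2S)-2-(3-hydroxy-4,5-dimethoxyphenyl)-7,8-dimethoxychroman-4-one | COc1cc([C@@H]2CC(=O)c3ccc(OC)c(OC)c3O2)cc(O)c1OC | target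

**Step count**
Total step count: 10. Longest linear sequence: 10 steps (1 to 12); 8 is bought and enters at step 7.

**Steps most likely to fail**

1. **Step 7.**
   - What may go wrong: the palladacycle may open the oxetane too slowly. Arylation by a second molecule of iodide, reductive elimination with norbornene retained, or plain reduction of the C–I bond could then take over. At the last stage, β-hydride elimination from the palladium alkoxide may outrun C–O bond formation.
   - Fallback (known chemistry): it sets out from 2 and comes back at 11.
   - Claisen–Schmidt condensation of 2 with bought 1-(2-hydroxy-3,4-dimethoxyphenyl)ethanone (CC(=O)c1ccc(OC)c(OC)c1O; KOH, EtOH, rt) should give the (E)-2'-hydroxychalcone F1.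
   - NaOAc in refluxing EtOH closes it by oxa-Michael addition to the racemic flavanone F2.
   - Kinetic resolution by asymmetric transfer hydrogenation (Cp*RhCl[(R,R)-TsDPEN], HCO2H/Et3N, EtOAc, rt) should reduce only the (2R) enantiomer, to the 2,4-cis (2R,4R)-chroman-4-ol F3.
   - The (2S) ketone is left untouched. It is 11, is separated by chromatography, and enters step 10.

2. **Step 8.**
   - What may go wrong: the C4 cation may lose H-3, and further hydride abstraction towards the flavylium ion would erase C2. Hydride abstraction at C2 may also compete.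
   - Fallback: it keeps C4 at the carboxyl oxidation level, so no C–H oxidation is needed. It sets out from 3 and comes back at 11.
   - Hydrogenation of 3 with RuCl2[(S)-BINAP] (H2, EtOH) gives the ethyl (3R)-hydroxy ester F4.
   - Mitsunobu etherification with bought 2,3-dimethoxyphenol (COc1cccc(O)c1OC; PPh3, DIAD, toluene, 0 °C) inverts the centre and gives the (3S)-aryloxy ester F5.
   - LiOH in THF/water at 0 °C gives the carboxylic acid F6.
   - Intramolecular Friedel–Crafts acylation (trifluoroacetic anhydride, CH2Cl2, 0 °C) can reach only the free position ortho to the ether oxygen, which is para to a methoxy group. It closes C4–C4a to give 11.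

3. **Step 2.**
   - What may go wrong: aryl migration may replace hydride migration in the diazonium adduct, turnover may be slow with this electron-rich aldehyde, or the Lewis acid may attack the MOM acetal.
   - Fallback: it sets out from 2 and comes back at 3.
   - Aldol addition of the lithium enolate of ethyl acetate (LiN(i-Pr)2, EtOAc, THF, −78 °C) gives the racemic β-hydroxy ester F7.
   - Activated MnO2 in CH2Cl2 oxidises its benzylic alcohol to 3.

**Further compounds**
F1 | step 7 | (E)-1-(2-hydroxy-3,4-dimethoxyphenyl)-3-[3,4-dimethoxy-5-(methoxymethoxy)phenyl]prop-2-en-1-one | COc1cc(/C=C/C(=O)c2ccc(OC)c(OC)c2O)cc(OCOC)c1OC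
F2 | step 7 | racemic 2-[3,4-dimethoxy-5-(methoxymethoxy)phenyl]-7,8-dimethoxychroman-4-one | COc1cc(C2CC(=O)c3ccc(OC)c(OC)c3O2)cc(OCOC)c1OC
F3 | step 7 | (2R,4R)-2-[3,4-dimethoxy-5-(methoxymethoxy)phenyl]-7,8-dimethoxychroman-4-ol | COc1cc([C@H]2C[C@@H](O)c3ccc(OC)c(OC)c3O2)cc(OCOC)c1OC
F4 | step 8 | ethyl (3R)-3-[3,4-dimethoxy-5-(methoxymethoxy)phenyl]-3-hydroxypropanoate | CCOC(=O)C[C@@H](O)c1cc(OC)c(OC)c(OCOC)c1
F5 | step 8 | ethyl (3S)-3-(2,3-dimethoxyphenoxy)-3-[3,4-dimethoxy-5-(methoxymethoxy)phenyl]propanoate | CCOC(=O)C[C@H](Oc1cccc(OC)c1OC)c1cc(OC)c(OC)c(OCOC)c1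
F6 | step 8 | (3S)-3-(2,3-dimethoxyphenoxy)-3-[3,4-dimethoxy-5-(methoxymethoxy)phenyl]propanoic acid | OC(=O)C[C@H](Oc1cccc(OC)c1OC)c1cc(OC)c(OC)c(OCOC)c1
F7 | step 2 | racemic ethyl 3-[3,4-dimethoxy-5-(methoxymethoxy)phenyl]-3-hydroxypropanoate | CCOC(=O)CC(O)c1cc(OC)c(OC)c(OCOC)c1
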